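Ring A bears four contiguous substituents (acyl at C1', OH at C2', prenyl at C3', OH at C4'), so it is not bought but built. The C1'–C2' and C5'–C6' bonds are cut, giving a terminal ynone (C1', C6') that already carries the (R)-carbinol and ring B, and a 2-prenyl-1-methoxy-1,3-bis(silyloxy)butadiene (C2'–C5'). One cycloaddition–aromatisation closes ring A, fixes the prenyl group between the two phenols and leaves both phenols free. The stereocentre comes from methyl (R)-glycidate. Every protecting group is a silyl ether, so a single buffered fluoride step ends the synthesis without acid that could close chromans.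

Key step: step 12

Remark on the chemistry: ring A is the 2,4-dihydroxy-3-prenylbenzoyl ring (C1'–C6') and ring B the 3,4-dihydroxy-5-prenylphenyl ring; prenyl = 3-methylbut-2-en-1-yl, TBS = tert-butyldimethylsilyl, TMS = trimethylsilyl; the double-bond geometry drawn for 17–19 is assumed to be of no consequence, because those carbons end up in the aromatic ring.

Step 1
Reactants: 1 5-bromo-2-hydroxybenzaldehyde
Product: 2 5-bromo-2-hydroxy-3-iodobenzaldehyde
Conditions: NIS, TFA (cat.), MeCN, 25 °C
Reagents that add atoms: N-iodosuccinimide, O=C1CCC(=O)N1I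
Why: Electrophilic aromatic iodination, in which the hydroxyl group (ortho) and the formyl group (meta) both direct to C3 while the para position is blocked by bromine, so only C3 should react.

Step 2
Reactants: 2 5-bromo-2-hydroxy-3-iodobenzaldehyde
Product: 3 5-bromo-3-iodobenzene-1,2-diol
Conditions: H2O2 (30 % aq.), NaOH, H2O/THF, 0 → 25 °C, under N2; then aq. HCl
Reagents that add atoms: hydrogen peroxide, OO
Why: Dakin oxidation, in which hydroperoxide adds to the aldehyde, the ortho-phenoxide ring migrates to oxygen and the aryl formate is hydrolysed in the same pot, the aryl halides being inert.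

Step 3
Reactants: 3 5-bromo-3-iodobenzene-1,2-diol
Product: 4 5-bromo-1,2-bis(tert-butyldimethylsilyloxy)-3-iodobenzene
Conditions: TBSCl, imidazole, DMF, 25 → 40 °C
Reagents that add atoms: tert-butyldimethylsilyl chloride, CC(C)(C)[Si](C)(C)Cl
Why: Imidazole-mediated O-silylation of both phenols; silyl ethers tolerate the organomagnesium steps and all leave together under fluoride at the end.

Step 4
Reactants: 4 5-bromo-1,2-bis(tert-butyldimethylsilyloxy)-3-iodobenzene; 5 prenyl bromide
Product: 7 5-bromo-1,2-bis(tert-butyldimethylsilyloxy)-3-(3-methylbut-2-en-1-yl)benzene, via arylmagnesium chloride 6 (not isolated)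
Conditions: i-PrMgCl·LiCl, THF, −40 °C; then CuBr·SMe2 (10 mol %), 5, −40 → 0 °C
Reagents that add atoms: none
Why: Iodine–magnesium exchange is far faster than bromine–magnesium exchange, so only C3 should be metalated, and copper-catalysed allylic substitution by the aryl cuprate formed from the excess Grignard reagent should attack the unhindered primary carbon of 5 to give the linear prenyl group.

Step 5
Reactants: 7 5-bromo-1,2-bis(tert-butyldimethylsilyloxy)-3-(3-methylbut-2-en-1-yl)benzene; 8 methyl (R)-glycidate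
Product: 10 methyl (R)-3-[3,4-bis(tert-butyldimethylsilyloxy)-5-(3-methylbut-2-en-1-yl)phenyl]-2-hydroxypropanoate, via arylmagnesium bromide 9 (not isolated)
Conditions: Mg, LiCl, THF, 25 °C; then CuI (10 mol %), 8, THF, −40 → −20 °C; aq. NH4Cl
Reagents that add atoms: none
Why: Grignard formation followed by copper-catalysed SN2 opening of the epoxide at its unsubstituted CH2, which at −40 °C should outrun addition to the ester; no bond to the stereocentre is made or broken, so the (R) configuration of 8 is carried into 10.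

Step 6
Reactants: 10 methyl (R)-3-[3,4-bis(tert-butyldimethylsilyloxy)-5-(3-methylbut-2-en-1-yl)phenyl]-2-hydroxypropanoate
Product: 11 methyl (R)-3-[3,4-bis(tert-butyldimethylsilyloxy)-5-(3-methylbut-2-en-1-yl)phenyl]-2-(tert-butyldimethylsilyloxy)propanoate
Conditions: TBSCl, imidazole, DMF, 25 °C
Reagents that add atoms: tert-butyldimethylsilyl chloride, CC(C)(C)[Si](C)(C)Cl
Why: Standard silylation of a secondary alcohol, which does not involve the stereocentre.

Step 7
Reactants: 11 methyl (R)-3-[3,4-bis(tert-butyldimethylsilyloxy)-5-(3-methylbut-2-en-1-yl)phenyl]-2-(tert-butyldimethylsilyloxy)propanoate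
Product: 12 (R)-3-[3,4-bis(tert-butyldimethylsilyloxy)-5-(3-methylbut-2-en-1-yl)phenyl]-2-(tert-butyldimethylsilyloxy)-N-methoxy-N-methylpropanamide
Conditions: MeNH(OMe)·HCl, i-PrMgCl, THF, −20 → 0 °C
Reagents that add atoms: N,O-dimethylhydroxylamine hydrochloride, CNOC.Cl
Why: Direct aminolysis of the ester by the chloromagnesium amide of N,O-dimethylhydroxylamine (Weinreb amide formation) at low temperature, conditions under which α-silyloxy esters should not epimerise.

Step 8
Reactants: 12 (R)-3-[3,4-bis(tert-butyldimethylsilyloxy)-5-(3-methylbut-2-en-1-yl)phenyl]-2-(tert-butyldimethylsilyloxy)-N-methoxy-N-methylpropanamide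
Product: 14 (R)-5-[3,4-bis(tert-butyldimethylsilyloxy)-5-(3-methylbut-2-en-1-yl)phenyl]-4-(tert-butyldimethylsilyloxy)pent-1-yn-3-one, via magnesium hemiaminal 13 (not isolated)
Conditions: HC≡CMgBr, THF, −20 → 0 °C; inverse quench into cold aq. NaHSO4
Reagents that add atoms: ethynylmagnesium bromide, C#C[Mg]Br
Why: Weinreb ketone synthesis, in which the chelated tetrahedral adduct 13 (its new carbon centre is transient) survives until the quench so that only one ethynyl group is delivered, and the cold acidic quench protonates the released amine before it can add to the ynone.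

Step 9
Reactants: 15 methyl acetoacetate; 5 prenyl bromide
Product: 16 methyl 2-acetyl-5-methylhex-4-enoate
Conditions: K2CO3, acetone, 56 °C (15 in slight excess)
Reagents that add atoms: none
Why: Acetoacetic ester C-alkylation with a reactive allylic bromide, the excess of 15 suppressing dialkylation; the new stereocentre forms racemic and is erased in step 10.

Step 10
Reactants: 16 methyl 2-acetyl-5-methylhex-4-enoate
Product: 17 methyl 2-(3-methylbut-2-en-1-yl)-3-(trimethylsilyloxy)but-2-enoate
Conditions: TMSCl, Et3N, toluene, 25 °C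
Reagents that add atoms: chlorotrimethylsilane, C[Si](C)(C)Cl
Why: O-silylation of the enol form of the β-keto ester, the first stage of the standard two-stage preparation of 1,3-bis(silyloxy)dienes.

Step 11
Reactants: 17 methyl 2-(3-methylbut-2-en-1-yl)-3-(trimethylsilyloxy)but-2-enoate
Product: 19 1-methoxy-2-(3-methylbut-2-en-1-yl)-1,3-bis(trimethylsilyloxy)buta-1,3-diene, via lithium dienolate 18 (not isolated)
Conditions: LDA, THF, −78 °C; then TMSCl, −78 → 20 °C
Reagents that add atoms: chlorotrimethylsilane, C[Si](C)(C)Cl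
Why: Kinetic γ-deprotonation of the β-silyloxy enoate gives the extended ester dienolate 18, which TMSCl should silylate on oxygen (Chan-type diene synthesis).

Step 12
Reactants: 14 (R)-5-[3,4-bis(tert-butyldimethylsilyloxy)-5-(3-methylbut-2-en-1-yl)phenyl]-4-(tert-butyldimethylsilyloxy)pent-1-yn-3-one; 19 1-methoxy-2-(3-methylbut-2-en-1-yl)-1,3-bis(trimethylsilyloxy)buta-1,3-diene
Product: 21 (R)-3-[3,4-bis(tert-butyldimethylsilyloxy)-5-(3-methylbut-2-en-1-yl)phenyl]-2-(tert-butyldimethylsilyloxy)-1-[2,4-dihydroxy-3-(3-methylbut-2-en-1-yl)phenyl]propan-1-one, via cyclohexadiene cycloadduct 20 (not isolated)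
Conditions: 19 (2 equiv), toluene, 25 → 70 °C; then citric acid, MeOH, 0 °C
Reagents that add atoms: none
Why: The electron-rich diene 19 should add to the electron-poor ynone 14 in a thermal, asynchronous [4+2] cycloaddition, the bond from the diene CH2 to the ynone β-carbon leading and the bond from the ketene acetal carbon to the α-carbon following, to give cyclohexa-1,4-diene 20; a stepwise Michael addition–ring closure would end at the same connectivity. The closest known reaction type is the Diels–Alder benzannulation of Danishefsky-, Brassard- and Chan-type oxygenated dienes with acetylenic ketones and esters, which gives resorcinol derivatives. Ring A is closed as a six-membered carbocycle by this intermolecular [4+2] cycloaddition, which forms C1'–C2' and C5'–C6'; it is aromatised when methanolysis of the silyl ketal at C2' expels methanol, the C4' silyl enol ether is cleaved and the dienone tautomerises. No stereocentre is created, since the ketal carbon of 20 becomes aromatic, and the (R) centre beside the carbonyl should be untouched by neutral heating and a weakly acidic work-up. The step needs regioselectivity, which the matched polarisation secures (nucleophilic diene CH2 terminus, electrophilic ynone β-carbon), so the acyl group lands at C1' and the prenyl group at C3' between the two oxygens. It also needs cleavage of the trimethylsilyl groups only, which methanolic citric acid secures because aryl and secondary TBS ethers are stable to it.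

Step 13
Reactants: 21 (R)-3-[3,4-bis(tert-butyldimethylsilyloxy)-5-(3-methylbut-2-en-1-yl)phenyl]-2-(tert-butyldimethylsilyloxy)-1-[2,4-dihydroxy-3-(3-methylbut-2-en-1-yl)phenyl]propan-1-one
Product: 22 (R)-1-[2,4-dihydroxy-3-(3-methylbut-2-en-1-yl)phenyl]-3-[3,4-dihydroxy-5-(3-methylbut-2-en-1-yl)phenyl]-2-hydroxypropan-1-one
Conditions: TBAF, AcOH (1:1), THF, 0 → 25 °C
Reagents that add atoms: none
Why: Fluoride-induced desilylation of the two aryl and one secondary TBS ethers, buffered with acetic acid so that neither epimerisation of the α-ketol nor cyclisation of a phenol onto a prenyl group is expected.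

Compound list
1 | 5-bromo-2-hydroxybenzaldehyde (5-bromosalicylaldehyde) | O=Cc1cc(Br)ccc1O | starting material
2 | 5-bromo-2-hydroxy-3-iodobenzaldehyde | O=Cc1cc(Br)cc(I)c1O | intermediate
3 | 5-bromo-3-iodobenzene-1,2-diol | Oc1cc(Br)cc(I)c1O | intermediate
4 | 5-bromo-1,2-bis(tert-butyldimethylsilyloxy)-3-iodobenzene | CC(C)(C)[Si](C)(C)Oc1cc(Br)cc(I)c1O[Si](C)(C)C(C)(C)C | intermediate
5 | prenyl bromide (1-bromo-3-methylbut-2-ene) | CC(C)=CCBr | starting material
6 | [5-bromo-2,3-bis(tert-butyldimethylsilyloxy)phenyl]magnesium chloride | CC(C)(C)[Si](C)(C)Oc1cc(Br)cc([Mg]Cl)c1O[Si](C)(C)C(C)(C)C | intermediate (not isolated)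
7 | 5-bromo-1,2-bis(tert-butyldimethylsilyloxy)-3-(3-methylbut-2-en-1-yl)benzene | CC(C)=CCc1cc(Br)cc(O[Si](C)(C)C(C)(C)C)c1O[Si](C)(C)C(C)(C)C | intermediate
8 | methyl (R)-glycidate (methyl (2R)-oxirane-2-carboxylate) | COC(=O)[C@H]1CO1 | starting material
9 | [3,4-bis(tert-butyldimethylsilyloxy)-5-(3-methylbut-2-en-1-yl)phenyl]magnesium bromide | CC(C)=CCc1cc([Mg]Br)cc(O[Si](C)(C)C(C)(C)C)c1O[Si](C)(C)C(C)(C)C | intermediate (not isolated)
10 | methyl (R)-3-[3,4-bis(tert-butyldimethylsilyloxy)-5-(3-methylbut-2-en-1-yl)phenyl]-2-hydroxypropanoate | COC(=O)[C@H](O)Cc1cc(CC=C(C)C)c(O[Si](C)(C)C(C)(C)C)c(O[Si](C)(C)C(C)(C)C)c1 | intermediate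
11 | methyl (R)-3-[3,4-bis(tert-butyldimethylsilyloxy)-5-(3-methylbut-2-en-1-yl)phenyl]-2-(tert-butyldimethylsilyloxy)propanoate | COC(=O)[C@H](O[Si](C)(C)C(C)(C)C)Cc1cc(CC=C(C)C)c(O[Si](C)(C)C(C)(C)C)c(O[Si](C)(C)C(C)(C)C)c1 | intermediate
12 | (R)-3-[3,4-bis(tert-butyldimethylsilyloxy)-5-(3-methylbut-2-en-1-yl)phenyl]-2-(tert-butyldimethylsilyloxy)-N-methoxy-N-methylpropanamide | CON(C)C(=O)[C@H](O[Si](C)(C)C(C)(C)C)Cc1cc(CC=C(C)C)c(O[Si](C)(C)C(C)(C)C)c(O[Si](C)(C)C(C)(C)C)c1 | intermediate
13 | bromomagnesium (4R)-5-[3,4-bis(tert-butyldimethylsilyloxy)-5-(3-methylbut-2-en-1-yl)phenyl]-4-(tert-butyldimethylsilyloxy)-3-[methoxy(methyl)amino]pent-1-yn-3-olate (tetrahedral adduct, C3 unassigned) | C#CC(O[Mg]Br)(N(C)OC)[C@H](O[Si](C)(C)C(C)(C)C)Cc1cc(CC=C(C)C)c(O[Si](C)(C)C(C)(C)C)c(O[Si](C)(C)C(C)(C)C)c1 | intermediate (not isolated)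
14 | (R)-5-[3,4-bis(tert-butyldimethylsilyloxy)-5-(3-methylbut-2-en-1-yl)phenyl]-4-(tert-butyldimethylsilyloxy)pent-1-yn-3-one | C#CC(=O)[C@H](O[Si](C)(C)C(C)(C)C)Cc1cc(CC=C(C)C)c(O[Si](C)(C)C(C)(C)C)c(O[Si](C)(C)C(C)(C)C)c1 | intermediate
15 | methyl acetoacetate | COC(=O)CC(C)=O | starting material
16 | methyl 2-acetyl-5-methylhex-4-enoate (racemic) | COC(=O)C(CC=C(C)C)C(C)=O | intermediate
17 | methyl 2-(3-methylbut-2-en-1-yl)-3-(trimethylsilyloxy)but-2-enoate | COC(=O)/C(CC=C(C)C)=C(/C)O[Si](C)(C)C | intermediate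
18 | lithium 1-methoxy-2-(3-methylbut-2-en-1-yl)-3-(trimethylsilyloxy)buta-1,3-dien-1-olate | C=C(O[Si](C)(C)C)/C(CC=C(C)C)=C(/OC)O[Li] | intermediate (not isolated)
19 | 1-methoxy-2-(3-methylbut-2-en-1-yl)-1,3-bis(trimethylsilyloxy)buta-1,3-diene | C=C(O[Si](C)(C)C)/C(CC=C(C)C)=C(/OC)O[Si](C)(C)C | intermediate
20 | (R)-3-[3,4-bis(tert-butyldimethylsilyloxy)-5-(3-methylbut-2-en-1-yl)phenyl]-2-(tert-butyldimethylsilyloxy)-1-[6-methoxy-5-(3-methylbut-2-en-1-yl)-4,6-bis(trimethylsilyloxy)cyclohexa-1,4-dien-1-yl]propan-1-one (both epimers at the ketal carbon) | CC(C)=CCC1=C(O[Si](C)(C)C)CC=C(C(=O)[C@H](O[Si](C)(C)C(C)(C)C)Cc2cc(CC=C(C)C)c(O[Si](C)(C)C(C)(C)C)c(O[Si](C)(C)C(C)(C)C)c2)C1(OC)O[Si](C)(C)C | intermediate (not isolated)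
21 | (R)-3-[3,4-bis(tert-butyldimethylsilyloxy)-5-(3-methylbut-2-en-1-yl)phenyl]-2-(tert-butyldimethylsilyloxy)-1-[2,4-dihydroxy-3-(3-methylbut-2-en-1-yl)phenyl]propan-1-one | CC(C)=CCc1cc(C[C@@H](O[Si](C)(C)C(C)(C)C)C(=O)c2ccc(O)c(CC=C(C)C)c2O)cc(O[Si](C)(C)C(C)(C)C)c1O[Si](C)(C)C(C)(C)C | intermediate
22 | (R)-1-[2,4-dihydroxy-3-(3-methylbut-2-en-1-yl)phenyl]-3-[3,4-dihydroxy-5-(3-methylbut-2-en-1-yl)phenyl]-2-hydroxypropan-1-one | CC(C)=CCc1cc(C[C@@H](O)C(=O)c2ccc(O)c(CC=C(C)C)c2O)cc(O)c1O | target

Total step count: 13. Longest linear sequence: 10 steps (steps 1–8, 12 and 13); the diene branch (steps 9–11) joins at step 12.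

Steps most likely to fail

Step 12. The hindered ketene acetal may stop after conjugate addition without closing the ring, the adduct may lose silanol in place of methanol and so keep a methyl ether at C2', or the terminal ynone may polymerise at the temperature the diene needs. The fallback sets out from Weinreb amide 12 and attaches a ready-made ring A by directed ortho-metalation. Commercial 1,3-bis(methoxymethoxy)benzene is lithiated between the two oxygens (n-BuLi, THF, 0 °C) and prenylated with 5 (CuBr·SMe2) to give 1,3-bis(methoxymethoxy)-2-(3-methylbut-2-en-1-yl)benzene F1. A second lithiation (n-BuLi, TMEDA, THF, 0 °C) gives [2,4-bis(methoxymethoxy)-3-(3-methylbut-2-en-1-yl)phenyl]lithium F2, which is added to 12 at −78 °C to give the ring A bis(methoxymethyl) ether of 21, ketone F3. Mild methanolysis of the two aryl acetals (catalytic HCl from AcCl in MeOH, 0 °C, closely monitored) comes back to the route at 21; material that also loses the carbinol silyl group converges on 22 in step 13. This fallback accepts a brief exposure to acid that the main route avoids.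

Step 5. The aryl Grignard reagent may add to the ester carbonyl, or halide may open the epoxide, in competition with copper-mediated attack at the epoxide CH2. The fallback sets out from 9 and uses an epoxide without a carbonyl group, commercial (R)-trityl glycidyl ether, C(OC[C@H]1CO1)(c1ccccc1)(c1ccccc1)c1ccccc1. Opening under the same copper catalysis gives (R)-1-[3,4-bis(tert-butyldimethylsilyloxy)-5-(3-methylbut-2-en-1-yl)phenyl]-3-(trityloxy)propan-2-ol F4. Silylation (TBSCl, imidazole, DMF) gives its TBS ether F5, and detritylation (CSA, MeOH/CH2Cl2, 0 °C) gives (R)-3-[3,4-bis(tert-butyldimethylsilyloxy)-5-(3-methylbut-2-en-1-yl)phenyl]-2-(tert-butyldimethylsilyloxy)propan-1-ol F6. Oxidation (TEMPO, PhI(OAc)2, MeCN/H2O) gives the corresponding (R)-propanoic acid F7, and amide coupling (EDC·HCl, HOBt, MeNH(OMe)·HCl, i-Pr2NEt, CH2Cl2) comes back to the route at 12.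

Step 4. The aryl copper species may attack the tertiary carbon of the prenyl electrophile, giving the reverse-prenyl isomer alongside the linear one. The fallback sets out from 6 and splits the prenylation into two regiochemically unambiguous operations. Quenching 6 with allyl bromide (CuBr·SMe2 cat., THF, −40 → 0 °C) gives 3-allyl-5-bromo-1,2-bis(tert-butyldimethylsilyloxy)benzene F8. Olefin cross-metathesis with 2-methylbut-2-ene (second-generation Grubbs catalyst RuCl2(=CHPh)(H2IMes)(PCy3), CH2Cl2, 40 °C) comes back to the route at 7.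

Further compounds
F1 | step 12 | 1,3-bis(methoxymethoxy)-2-(3-methylbut-2-en-1-yl)benzene | COCOc1cccc(OCOC)c1CC=C(C)C
F2 | step 12 | [2,4-bis(methoxymethoxy)-3-(3-methylbut-2-en-1-yl)phenyl]lithium | COCOc1ccc([Li])c(OCOC)c1CC=C(C)C
F3 | step 12 | (R)-1-[2,4-bis(methoxymethoxy)-3-(3-methylbut-2-en-1-yl)phenyl]-3-[3,4-bis(tert-butyldimethylsilyloxy)-5-(3-methylbut-2-en-1-yl)phenyl]-2-(tert-butyldimethylsilyloxy)propan-1-one | CC(C)=CCc1cc(C[C@@H](O[Si](C)(C)C(C)(C)C)C(=O)c2ccc(OCOC)c(CC=C(C)C)c2OCOC)cc(O[Si](C)(C)C(C)(C)C)c1O[Si](C)(C)C(C)(C)C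
F4 | step 5 | (R)-1-[3,4-bis(tert-butyldimethylsilyloxy)-5-(3-methylbut-2-en-1-yl)phenyl]-3-(trityloxy)propan-2-ol | CC(C)=CCc1cc(C[C@@H](O)COC(c2ccccc2)(c2ccccc2)c2ccccc2)cc(O[Si](C)(C)C(C)(C)C)c1O[Si](C)(C)C(C)(C)C
F5 | step 5 | (R)-1-[3,4-bis(tert-butyldimethylsilyloxy)-5-(3-methylbut-2-en-1-yl)phenyl]-2-(tert-butyldimethylsilyloxy)-3-(trityloxy)propane | CC(C)=CCc1cc(C[C@@H](O[Si](C)(C)C(C)(C)C)COC(c2ccccc2)(c2ccccc2)c2ccccc2)cc(O[Si](C)(C)C(C)(C)C)c1O[Si](C)(C)C(C)(C)C
F6 | step 5 | (R)-3-[3,4-bis(tert-butyldimethylsilyloxy)-5-(3-methylbut-2-en-1-yl)phenyl]-2-(tert-butyldimethylsilyloxy)propan-1-ol | CC(C)=CCc1cc(C[C@@H](O[Si](C)(C)C(C)(C)C)CO)cc(O[Si](C)(C)C(C)(C)C)c1O[Si](C)(C)C(C)(C)C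
F7 | step 5 | (R)-3-[3,4-bis(tert-butyldimethylsilyloxy)-5-(3-methylbut-2-en-1-yl)phenyl]-2-(tert-butyldimethylsilyloxy)propanoic acid | CC(C)=CCc1cc(C[C@@H](O[Si](C)(C)C(C)(C)C)C(=O)O)cc(O[Si](C)(C)C(C)(C)C)c1O[Si](C)(C)C(C)(C)C
F8 | step 4 | 3-allyl-5-bromo-1,2-bis(tert-butyldimethylsilyloxy)benzene | C=CCc1cc(Br)cc(O[Si](C)(C)C(C)(C)C)c1O[Si](C)(C)C(C)(C)C
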